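**Retrosynthetic overview**
1. Target 13 comes from the bis-N-tosyl pyrrole ester 12 by removal of the two indole sulfonyl groups.
2. The pyrrole ring is formed last: bonds C2–C3 and C4–C5 are made in one pot by a new aldol/Horner–Wadsworth–Emmons ("Hinsberg–Horner") annulation of 1,2-diketone 6 with phosphonoglycinate 10, which gives the 2-CO2Me/5-H pattern directly.
3. Diketone 6 comes from two indol-3-yl Grignard units (chemoselective iodine–magnesium exchange on 5-bromo-3-iodo-1-tosylindole 3) and the bis-Weinreb amide of oxalic acid; no palladium step touches the aryl bromides.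
4. Reagent 10 comes from methyl N-benzylglycinate by Kabachnik–Fields phosphonomethylation with formaldehyde and diethyl phosphite, then hydrogenolytic N-debenzylation and N-acetylation.
5. Ring order: both indole rings are bought as 5-bromoindole; the central pyrrole is the only ring built.

Assumption: the target has no stereocentre and no configurationally stable axis, so it is one achiral compound and no enantiocontrol is needed.

**Route**

Step 1
Reactants: 1 5-bromo-1H-indole
Product: 3 5-bromo-3-iodo-1-(4-methylbenzenesulfonyl)-1H-indole, via 5-bromo-3-iodo-1H-indole 2 (not isolated)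
Conditions: I2 (1.05 equiv), KOH (4 equiv), DMF, rt; then TsCl (1.3 equiv), 0 °C → rt
Reagents that add atoms: iodine, [I][I]; 4-methylbenzenesulfonyl chloride, Cc1ccc(cc1)S(Cl)(=O)=O
Why: Electrophilic iodination of the indole occurs only at C3, its most nucleophilic position, and the crude, sensitive 3-iodoindole is N-sulfonylated in the same basic DMF solution (electrophilic aromatic substitution followed by N-sulfonylation).

Step 2
Reactants: 3 5-bromo-3-iodo-1-(4-methylbenzenesulfonyl)-1H-indole (2.2 equiv); 4 N,N'-dimethoxy-N,N'-dimethyloxamide (1.0 equiv)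
Product: 6 1,2-bis[5-bromo-1-(4-methylbenzenesulfonyl)-1H-indol-3-yl]ethane-1,2-dione, via indol-3-ylmagnesium chloride 5 (not isolated)
Conditions: iPrMgCl·LiCl (1.05 equiv per 3), THF, −40 °C; then 4, −40 °C → rt; aq. NH4Cl
Reagents that add atoms: none
Why: Iodine–magnesium exchange at −40 °C is far faster at the carbon–iodine bond than at the carbon–bromine bond, and each Weinreb amide carbon of 4 takes up one aryl group and stays as a chelated tetrahedral adduct until work-up releases the 1,2-diketone (halogen–metal exchange and Weinreb ketone synthesis).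

Step 3
Reactants: 7 methyl N-benzylglycinate
Product: 8 methyl N-benzyl-N-[(diethoxyphosphoryl)methyl]glycinate
Conditions: (CH2O)n (1.1 equiv), HP(O)(OEt)2 (1.05 equiv), toluene, 80 °C
Reagents that add atoms: formaldehyde (as paraformaldehyde), C=O; diethyl phosphite, CCO[PH](=O)OCC
Why: The secondary amine condenses with formaldehyde to an N-methylene iminium ion that is trapped by diethyl phosphite at phosphorus, and a secondary amine can be phosphonomethylated only once (Kabachnik–Fields, or phospha-Mannich, reaction).

Step 4
Reactants: 8 methyl N-benzyl-N-[(diethoxyphosphoryl)methyl]glycinate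
Product: 10 methyl N-acetyl-N-[(diethoxyphosphoryl)methyl]glycinate, via methyl N-[(diethoxyphosphoryl)methyl]glycinate 9 (not isolated)
Conditions: H2 (1 atm), Pd(OH)2/C (cat.), MeOH, rt; filter, evaporate; then Ac2O (1.5 equiv), Et3N, DMAP (cat.), CH2Cl2, 0 °C → rt
Reagents that add atoms: acetic anhydride, CC(=O)OC(C)=O
Why: Hydrogenolysis cleaves only the benzylic C–N bond while the ester and phosphonate are inert, and the crude secondary amine is acetylated at once, which blocks diketopiperazine formation and makes both flanking CH2 groups acidic enough for the annulation (catalytic hydrogenolysis followed by N-acylation).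

Step 5
Reactants: 6 1,2-bis[5-bromo-1-(4-methylbenzenesulfonyl)-1H-indol-3-yl]ethane-1,2-dione; 10 methyl N-acetyl-N-[(diethoxyphosphoryl)methyl]glycinate
Product: 12 methyl 3,4-bis[5-bromo-1-(4-methylbenzenesulfonyl)-1H-indol-3-yl]-1H-pyrrole-2-carboxylate, via aldol adduct 11 (not isolated)
Conditions: 10 (1.3 equiv), KN(SiMe3)2 (1.4 equiv), THF, −78 °C; add 6; then KN(SiMe3)2 (2.0 equiv), −78 °C → 40 °C; aq. NH4Cl
Reagents that add atoms: none
Why: Proposed new method: a one-pot "Hinsberg–Horner" annulation of a 1,2-diketone with an N-acyl-N-(phosphonomethyl)glycinate, a reagent designed so that its two CH2 groups react differently – the more acidic glycinate CH2 is deprotonated first and adds to one carbonyl of 6 (the aldol half of a Hinsberg pyrrole synthesis, giving 11), further base then generates the N-acyl-α-aminomethylphosphonate carbanion, which closes the five-membered ring on the neighbouring ketone and collapses by Horner–Wadsworth–Emmons loss of diethyl phosphate to a C4=C5 bond bearing only hydrogen, after which the C3 oxygen is expelled (as hydroxide or, after N-to-O acetyl transfer, as acetate) with aromatisation as driving force and the activated N-acetyl group is lost, so the N–H pyrrole forms directly as its potassium salt; the closest known reaction types are the Hinsberg synthesis of pyrrole-2,5-dicarboxylates from 1,2-diketones and N-acyl iminodiacetates, the Horner–Wadsworth–Emmons synthesis of enamides from N-acylaminomethylphosphonates, and the double-Wittig annulation of 1,2-diketones to 3,4-disubstituted thiophenes and furans, but the mixed aldol/olefination pairing that gives a 5-unsubstituted pyrrole-2-carboxylate in one step has not been described.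

Step 6
Reactants: 12 methyl 3,4-bis[5-bromo-1-(4-methylbenzenesulfonyl)-1H-indol-3-yl]-1H-pyrrole-2-carboxylate
Product: 13 methyl 3,4-bis(5-bromo-1H-indol-3-yl)-1H-pyrrole-2-carboxylate
Conditions: Cs2CO3 (6 equiv), THF/MeOH (2:1), rt → 45 °C
Reagents that add atoms: none
Why: Methoxide attacks the sulfur of the N-sulfonyl indoles and frees both indole N–H groups, while the methyl ester can only transesterify to itself and the aryl bromides are inert (nucleophilic N-desulfonylation).

**Compound list**
1 | 5-bromo-1H-indole | Brc1ccc2[nH]ccc2c1 | starting material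
2 | 5-bromo-3-iodo-1H-indole | Brc1ccc2[nH]cc(I)c2c1 | intermediate
3 | 5-bromo-3-iodo-1-(4-methylbenzenesulfonyl)-1H-indole | Cc1ccc(cc1)S(=O)(=O)n1cc(I)c2cc(Br)ccc12 | intermediate
4 | N,N'-dimethoxy-N,N'-dimethyloxamide | CON(C)C(=O)C(=O)N(C)OC | starting material
5 | [5-bromo-1-(4-methylbenzenesulfonyl)-1H-indol-3-yl]magnesium chloride (LiCl complex, in THF solution) | Cc1ccc(cc1)S(=O)(=O)n1cc([Mg]Cl)c2cc(Br)ccc12 | intermediate
6 | 1,2-bis[5-bromo-1-(4-methylbenzenesulfonyl)-1H-indol-3-yl]ethane-1,2-dione | O=C(C(=O)c1cn(S(=O)(=O)c2ccc(C)cc2)c2ccc(Br)cc12)c1cn(S(=O)(=O)c2ccc(C)cc2)c2ccc(Br)cc12 | intermediate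
7 | methyl N-benzylglycinate | COC(=O)CNCc1ccccc1 | starting material
8 | methyl N-benzyl-N-[(diethoxyphosphoryl)methyl]glycinate | CCOP(=O)(CN(CC(=O)OC)Cc1ccccc1)OCC | intermediate
9 | methyl N-[(diethoxyphosphoryl)methyl]glycinate | CCOP(=O)(CNCC(=O)OC)OCC | intermediate
10 | methyl N-acetyl-N-[(diethoxyphosphoryl)methyl]glycinate | CCOP(=O)(CN(CC(=O)OC)C(C)=O)OCC | intermediate
11 | methyl 2-{acetyl[(diethoxyphosphoryl)methyl]amino}-3,4-bis[5-bromo-1-(4-methylbenzenesulfonyl)-1H-indol-3-yl]-3-hydroxy-4-oxobutanoate (potassium alkoxide in the flask; diastereomer mixture, both stereocentres are destroyed on aromatisation) | COC(=O)C(N(CP(=O)(OCC)OCC)C(C)=O)C(O)(C(=O)c1cn(S(=O)(=O)c2ccc(C)cc2)c2ccc(Br)cc12)c1cn(S(=O)(=O)c2ccc(C)cc2)c2ccc(Br)cc12 | intermediate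
12 | methyl 3,4-bis[5-bromo-1-(4-methylbenzenesulfonyl)-1H-indol-3-yl]-1H-pyrrole-2-carboxylate | COC(=O)c1[nH]cc(-c2cn(S(=O)(=O)c3ccc(C)cc3)c3ccc(Br)cc23)c1-c1cn(S(=O)(=O)c2ccc(C)cc2)c2ccc(Br)cc12 | intermediate
13 | methyl 3,4-bis(5-bromo-1H-indol-3-yl)-1H-pyrrole-2-carboxylate (achiral) | COC(=O)c1[nH]cc(-c2c[nH]c3ccc(Br)cc23)c1-c1c[nH]c2ccc(Br)cc12 | target

**Step count and risk**

Total steps: 6. Longest linear sequence: 4 steps (1 → 3 → 6 → 12 → 13 through steps 1, 2, 5, 6; the reagent arm 7 → 8 → 10 → 12 → 13 through steps 3, 4, 5, 6 is equally long).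

The three steps most likely to fail:

Step 5 (the proposed new annulation). The phosphonate carbon may not be deprotonated under KN(SiMe3)2, so the reaction could stall at aldol adduct 11 or at the cyclic β-hydroxyphosphonate. The aldolate could also undergo α-ketol rearrangement, and the enolate could add to C2 of the 3-acyl-N-sulfonylindole. The fallback uses known chemistry and sets out from 6. A classical Hinsberg pyrrole synthesis is run with dimethyl N-acetyliminodiacetate F1 (made from commercial dimethyl iminodiacetate hydrochloride with Ac2O/Et3N) and KOtBu in THF/t-BuOH. Both CH2 groups are then ester-activated, and the product is dimethyl 3,4-bis[5-bromo-1-(4-methylbenzenesulfonyl)-1H-indol-3-yl]-1H-pyrrole-2,5-dicarboxylate F2. Treatment with LiOH in THF/MeOH/H2O at 60 °C removes both tosyl groups and saponifies one ester only, because the carboxylate and pyrrolide charges protect the second ester. This gives 3,4-bis(5-bromo-1H-indol-3-yl)-5-(methoxycarbonyl)-1H-pyrrole-2-carboxylic acid F3. Protodecarboxylation of this pyrrole-2-carboxylic acid in TFA/CH2Cl2 at rt → 40 °C returns to the route at 13.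

Step 2 (double Grignard addition). The second addition to the α-keto Weinreb amide may be slow with the hindered, electron-poor indolyl Grignard, and some bromine–magnesium exchange could occur. The fallback sets out from 3. A Stille coupling of 2 equiv of 3 with bis(tributylstannyl)acetylene uses Pd(PPh3)4 (zerovalent palladium) in toluene at 80 °C, where oxidative addition into the carbon–iodine bond is much faster than into carbon–bromine. It gives 1,2-bis[5-bromo-1-(4-methylbenzenesulfonyl)-1H-indol-3-yl]ethyne F4. Oxidation of this diarylalkyne with KMnO4/NaHCO3/MgSO4 in aqueous acetone (or I2 in DMSO at 130 °C) gives the benzil-type diketone and comes back to the route at 6.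

Step 6 (double N-detosylation). Cleavage may be incomplete, and the methyl tosylate formed could N-methylate the pyrrole or indole anions. The fallback sets out from 12. Exhaustive hydrolysis with KOH in MeOH/H2O/THF at reflux removes both tosyl groups and the ester, giving 3,4-bis(5-bromo-1H-indol-3-yl)-1H-pyrrole-2-carboxylic acid F5. Chemoselective O-methylation of the carboxylic acid with Me3SiCHN2 in toluene/MeOH at 0 °C leaves the three N–H groups untouched and comes back to the route at 13.

**Further compounds**
F1 | step 5 | dimethyl N-acetyliminodiacetate | COC(=O)CN(CC(=O)OC)C(C)=O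
F2 | step 5 | dimethyl 3,4-bis[5-bromo-1-(4-methylbenzenesulfonyl)-1H-indol-3-yl]-1H-pyrrole-2,5-dicarboxylate | COC(=O)c1[nH]c(C(=O)OC)c(-c2cn(S(=O)(=O)c3ccc(C)cc3)c3ccc(Br)cc23)c1-c1cn(S(=O)(=O)c2ccc(C)cc2)c2ccc(Br)cc12
F3 | step 5 | 3,4-bis(5-bromo-1H-indol-3-yl)-5-(methoxycarbonyl)-1H-pyrrole-2-carboxylic acid | COC(=O)c1[nH]c(C(=O)O)c(-c2c[nH]c3ccc(Br)cc23)c1-c1c[nH]c2ccc(Br)cc12
F4 | step 2 | 1,2-bis[5-bromo-1-(4-methylbenzenesulfonyl)-1H-indol-3-yl]ethyne | Cc1ccc(cc1)S(=O)(=O)n1cc(C#Cc2cn(S(=O)(=O)c3ccc(C)cc3)c3ccc(Br)cc23)c2cc(Br)ccc12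
F5 | step 6 | 3,4-bis(5-bromo-1H-indol-3-yl)-1H-pyrrole-2-carboxylic acid | OC(=O)c1[nH]cc(-c2c[nH]c3ccc(Br)cc23)c1-c1c[nH]c2ccc(Br)cc12
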